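Ring D, the 2H-pyran O1'–C2'(Me)2–C3'=C4' fused across C10=C11 of oxepine ring C, is read as a C11 prenyl chain whose tertiary carbon C2' has been bonded to the C10 enol oxygen. Cutting O1'–C2' therefore leads back to a C11-prenylated dibenzo[b,f]oxepin-10-one that already carries the ring A prenyl group and has both phenols masked as pivalates. In a single operation DDQ removes hydride from C4' of the enolised ketone and the resulting 1-oxatriene closes to ring D; the C10 enol is the only free hydroxyl beside a prenyl group. The tricyclic ketone is assembled by Ullmann etherification and Friedel–Crafts acylation.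

Key step: step 8

Remark on numbering: locants follow dibenzo[b,f]oxepine. Ring A is C1–C4 with C4a and C11a, ring B is C6–C9 with C5a and C9a, ring C holds O5, C10 and C11, and ring D is O1', C2', C3', C4'.

Assumption: salts that exist only until aqueous work-up (the cesium carboxylate in step 1, the sodium phenoxides in step 9) are treated as forms of the product and are not numbered. The target is achiral, and the single stereocentre of 13 (racemic) is erased in step 8.

Step 1
Reactants: 1 3-methoxyphenol; 2 2-bromo-4-methoxyphenylacetic acid
Product: 3 2-[4-methoxy-2-(3-methoxyphenoxy)phenyl]acetic acid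
Conditions: CuI (10 mol%), N,N-dimethylglycine (30 mol%), Cs2CO3 (3 equiv), 1,4-dioxane, 100 °C, argon; then aq. HCl
Reagents that add atoms: none
Why: Copper-catalysed Ullmann diaryl ether synthesis, in which the cesium phenoxide of 1 displaces the aryl bromide of 2 while the neighbouring acetic acid side chain is carried as its carboxylate, a much poorer nucleophile than the phenoxide.

Step 2
Reactants: 3 2-[4-methoxy-2-(3-methoxyphenoxy)phenyl]acetic acid
Product: 4 3,7-dimethoxydibenzo[b,f]oxepin-10(11H)-one
Conditions: PPA, 80 °C
Reagents that add atoms: none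
Why: Intramolecular Friedel–Crafts acylation, in which the activated acid attacks the phenoxy ring ortho to the ether oxygen and para to its methoxy group, a site more accessible than the one between the two oxygens, and so closes the seven-membered ring C.

Step 3
Reactants: 4 3,7-dimethoxydibenzo[b,f]oxepin-10(11H)-one
Product: 5 2-bromo-3,7-dimethoxydibenzo[b,f]oxepin-10(11H)-one
Conditions: NBS (1.0 equiv), MeCN, 0 °C, dark
Reagents that add atoms: N-bromosuccinimide, O=C1CCC(=O)N1Br
Why: Electrophilic aromatic bromination should go to C2 of ring A, which is ortho to the C3 methoxy group, para to O5 and unhindered, whereas ring B is deactivated by the C10 carbonyl, C4 lies between two oxygens, and the C11 methylene does not enolise fast enough without acid or light.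

Step 4
Reactants: 5 2-bromo-3,7-dimethoxydibenzo[b,f]oxepin-10(11H)-one
Product: 7 2-bromo-3,7-dihydroxydibenzo[b,f]oxepin-10(11H)-one, via bis(dibromoboryl) ether 6 (not isolated)
Conditions: BBr3 (4 equiv), CH2Cl2, –78 °C to rt; then H2O
Reagents that add atoms: none
Why: Lewis acid demethylation of aryl methyl ethers, in which BBr3 binds each methoxy oxygen and bromide attacks the methyl carbon by SN2, so the diaryl ether, the ketone and the aryl bromide should survive and the aryl borate 6 is hydrolysed on work-up.

Step 5
Reactants: 7 2-bromo-3,7-dihydroxydibenzo[b,f]oxepin-10(11H)-one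
Product: 8 2-bromo-10-oxo-10,11-dihydrodibenzo[b,f]oxepine-3,7-diyl bis(2,2-dimethylpropanoate)
Conditions: PivCl (2.3 equiv), Et3N (3 equiv), DMAP (5 mol%), CH2Cl2, 0 °C
Reagents that add atoms: pivaloyl chloride, CC(C)(C)C(=O)Cl
Why: DMAP-catalysed O-acylation of phenols is far faster than acylation of the weakly enolised C10 ketone, so a small excess of acid chloride at 0 °C should give only the bis-pivalate.

Step 6
Reactants: 8 2-bromo-10-oxo-10,11-dihydrodibenzo[b,f]oxepine-3,7-diyl bis(2,2-dimethylpropanoate); 9 tributyl(3-methylbut-2-enyl)stannane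
Product: 10 2-(3-methylbut-2-enyl)-10-oxo-10,11-dihydrodibenzo[b,f]oxepine-3,7-diyl bis(2,2-dimethylpropanoate)
Conditions: Pd(PPh3)4 (5 mol%), DMF, 90 °C, argon
Reagents that add atoms: tributyl(3-methylbut-2-enyl)stannane (9), CC(C)=CC[Sn](CCCC)(CCCC)CCCC
Why: Stille cross-coupling, in which oxidative addition into the C2–Br bond, transfer of the prenyl group from tin and reductive elimination through the unsubstituted allyl terminus should give the linear prenyl arene under base-free conditions that spare the pivalates and the acidic C11 methylene.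

Step 7
Reactants: 10 2-(3-methylbut-2-enyl)-10-oxo-10,11-dihydrodibenzo[b,f]oxepine-3,7-diyl bis(2,2-dimethylpropanoate); 11 1-bromo-3-methylbut-2-ene (prenyl bromide)
Product: 13 rac-2,11-bis(3-methylbut-2-enyl)-10-oxo-10,11-dihydrodibenzo[b,f]oxepine-3,7-diyl bis(2,2-dimethylpropanoate), via lithium enolate 12 (not isolated)
Conditions: LiN(SiMe3)2 (1.05 equiv), THF, –78 °C; then 11 (1.1 equiv), –78 to 0 °C
Reagents that add atoms: 1-bromo-3-methylbut-2-ene (11), CC(C)=CCBr
Why: Enolate C-alkylation by SN2, in which the lithium enolate 12 in THF should react with the soft allylic bromide at carbon and stop at monoalkylation because the remaining C11–H is tertiary and hindered; the new C11 stereocentre forms as a racemate, which is acceptable because step 8 removes it.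

Step 8
Reactants: 13 rac-2,11-bis(3-methylbut-2-enyl)-10-oxo-10,11-dihydrodibenzo[b,f]oxepine-3,7-diyl bis(2,2-dimethylpropanoate)
Product: 16 dipivalate of the target, via enol tautomer 14 (not isolated), via alkylidene dienone 15 (not isolated)
Conditions: DDQ (1.1 equiv), PPTS (10 mol%), 1,4-dioxane, 80 °C, argon, dark
Reagents that add atoms: none
Why: Proposed new method: the closest known reaction type is the DDQ dehydrogenative cyclisation of ortho-prenyl phenols and of enolised 2-prenyl 1,3-dicarbonyl compounds to 2,2-dimethyl-2H-pyrans, extended here to the enol of an alpha-prenyl alpha-aryl ketone and supported by the familiar DDQ dehydrogenation of enolisable ketones. The C11–H of 13 is benzylic and alpha to the C10 carbonyl, so the pyridinium/pyridine pair should equilibrate 13 with enol 14, from whose doubly allylic C4' methylene DDQ takes hydride to give a cation spread from the enol oxygen to C2'; loss of the O–H proton then leaves the 1-oxatriene 15 (O=C10–C11=C4'–C3'=C2'). The six-membered ring D closes by a thermal disrotatory oxa-6π electrocyclisation that forms the O1'–C2' bond, the reactive Z geometry at C11=C4' being reachable by rotation at the cation stage, and closure is favoured because it replaces a twisted cross-conjugated exocyclic dienone by a stilbene-like enol ether. No stereocentre is formed and the racemic C11 centre of 13 is erased. The selectivity required is between the two prenyl groups, and it is secured because only the C11 prenyl group adjoins a free (enol) hydroxyl, whereas the ring A prenyl group adjoins a pivalate that cannot give a quinone methide and damps hydride donation from ring A; a single equivalent of DDQ limits over-oxidation.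

Step 9
Reactants: 16 dipivalate of the target
Product: 17 target
Conditions: NaOMe (3 equiv), degassed MeOH/THF, 0 °C to rt, argon; then AcOH
Reagents that add atoms: none
Why: Base-mediated transesterification (methanolysis) of aryl esters, in which methoxide attacks the pivaloyl carbonyls and expels the phenoxides while the prenyl group, the 2H-pyran enol ether and the diaryl ether are inert to base, and mild acidification returns the free phenols.

Compound list
1 | 3-methoxyphenol | COc1cccc(O)c1 | starting material
2 | 2-bromo-4-methoxyphenylacetic acid | COc1ccc(CC(=O)O)c(Br)c1 | starting material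
3 | 2-[4-methoxy-2-(3-methoxyphenoxy)phenyl]acetic acid | COc1cccc(Oc2cc(OC)ccc2CC(=O)O)c1 | intermediate
4 | 3,7-dimethoxydibenzo[b,f]oxepin-10(11H)-one | COc1ccc2CC(=O)c3ccc(OC)cc3Oc2c1 | intermediate
5 | 2-bromo-3,7-dimethoxydibenzo[b,f]oxepin-10(11H)-one | COc1cc2Oc3cc(OC)ccc3C(=O)Cc2cc1Br | intermediate
6 | 2-bromo-3,7-bis(dibromoboryloxy)dibenzo[b,f]oxepin-10(11H)-one | BrB(Br)Oc1cc2Oc3cc(OB(Br)Br)ccc3C(=O)Cc2cc1Br | intermediate (not isolated)
7 | 2-bromo-3,7-dihydroxydibenzo[b,f]oxepin-10(11H)-one | Oc1cc2Oc3cc(O)ccc3C(=O)Cc2cc1Br | intermediate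
8 | 2-bromo-10-oxo-10,11-dihydrodibenzo[b,f]oxepine-3,7-diyl bis(2,2-dimethylpropanoate) | CC(C)(C)C(=O)Oc1cc2Oc3cc(OC(=O)C(C)(C)C)ccc3C(=O)Cc2cc1Br | intermediate
9 | tributyl(3-methylbut-2-enyl)stannane | CC(C)=CC[Sn](CCCC)(CCCC)CCCC | starting material
10 | 2-(3-methylbut-2-enyl)-10-oxo-10,11-dihydrodibenzo[b,f]oxepine-3,7-diyl bis(2,2-dimethylpropanoate) | CC(C)=CCc1cc2CC(=O)c3ccc(OC(=O)C(C)(C)C)cc3Oc2cc1OC(=O)C(C)(C)C | intermediate
11 | 1-bromo-3-methylbut-2-ene (prenyl bromide) | CC(C)=CCBr | starting material
12 | lithium enolate of 10 (lithium 10-oxido-dibenzo[b,f]oxepine) | CC(C)=CCc1cc2C=C([O-])c3ccc(OC(=O)C(C)(C)C)cc3Oc2cc1OC(=O)C(C)(C)C.[Li+] | intermediate (not isolated)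
13 | rac-2,11-bis(3-methylbut-2-enyl)-10-oxo-10,11-dihydrodibenzo[b,f]oxepine-3,7-diyl bis(2,2-dimethylpropanoate) (racemate, one enantiomer drawn) | CC(C)=CCc1cc2c(cc1OC(=O)C(C)(C)C)Oc1cc(OC(=O)C(C)(C)C)ccc1C(=O)[C@H]2CC=C(C)C | intermediate
14 | 10-hydroxy-2,11-bis(3-methylbut-2-enyl)dibenzo[b,f]oxepine-3,7-diyl bis(2,2-dimethylpropanoate) (enol of 13) | CC(C)=CCC1=C(O)c2ccc(OC(=O)C(C)(C)C)cc2Oc2cc(OC(=O)C(C)(C)C)c(CC=C(C)C)cc12 | intermediate (not isolated)
15 | (Z)-11-(3-methylbut-2-enylidene)-2-(3-methylbut-2-enyl)-10-oxo-10,11-dihydrodibenzo[b,f]oxepine-3,7-diyl bis(2,2-dimethylpropanoate) | CC(C)=C/C=C1\C(=O)c2ccc(OC(=O)C(C)(C)C)cc2Oc2cc(OC(=O)C(C)(C)C)c(CC=C(C)C)cc12 | intermediate (not isolated)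
16 | dipivalate of the target | CC(C)=CCc1cc2c(cc1OC(=O)C(C)(C)C)Oc1cc(OC(=O)C(C)(C)C)ccc1C1=C2C=CC(C)(C)O1 | intermediate
17 | target | CC(C)=CCc1cc2c(cc1O)Oc1cc(O)ccc1C1=C2C=CC(C)(C)O1 | target

Total step count: 9
Longest linear sequence: 9 steps (1 or 2 to 17)

Steps most likely to fail

Risk 1 (step 8, the proposed new method). Enolisation of 13 may be too slow, so that hydride abstraction from the ring A benzylic methylene, or further oxidation of the product, competes with the wanted dehydrogenation. The fallback uses known chemistry and sets out from 10. The lithium enolate 12 (LiN(SiMe3)2, THF, –78 °C) is added to 3-methylbut-2-enal in a directed aldol reaction and should give the 11-(1-hydroxy-3-methylbut-2-enyl) ketone F1 as a diastereomer mixture. Treatment with MsCl and Et3N in CH2Cl2 (0 °C to rt) should form the methanesulfonate F2, which eliminates in the flask by E1cB to the dienone 15. Dienone 15 then closes by the same oxa-6π electrocyclisation, if necessary on gentle warming, and the route is rejoined at 16.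

Risk 2 (step 7). The ambident enolate may alkylate on oxygen, alkylate twice at C11, or take up a pivaloyl group from a neighbouring molecule. The fallback sets out from 10 and swaps the SN2 alkylation for a Tsuji–Trost allylic alkylation: enolate 12 is treated with 3-methylbut-2-enyl acetate and Pd(PPh3)4 (5 mol%) in THF at rt. The soft prenyl–palladium electrophile should be attacked by carbon at its unsubstituted terminus, and any O-allylated material is re-ionised by the catalyst and funnelled to the C-alkylated ketone. The fallback rejoins the route at 13 and makes no new compound, none (F0).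

Risk 3 (step 6). Coupling may occur through the substituted allyl terminus (reverse prenyl), or the stannane may be lost by protodestannylation before a sluggish transmetalation. The fallback sets out from 8. Stille coupling with allyltributylstannane (Pd(PPh3)4, DMF, 90 °C), which has no regiochemical ambiguity, should give the 2-allyl ketone F3. Olefin cross-metathesis of F3 with excess 2-methylbut-2-ene (second-generation Grubbs catalyst, CH2Cl2, 40 °C) then converts the allyl into the prenyl group, and the route is rejoined at 10.

Further compounds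
F1 | step 8 | rac-11-(1-hydroxy-3-methylbut-2-enyl)-2-(3-methylbut-2-enyl)-10-oxo-10,11-dihydrodibenzo[b,f]oxepine-3,7-diyl bis(2,2-dimethylpropanoate) (diastereomer mixture, configuration undefined) | CC(C)=CC(O)C1C(=O)c2ccc(OC(=O)C(C)(C)C)cc2Oc2cc(OC(=O)C(C)(C)C)c(CC=C(C)C)cc12
F2 | step 8 | methanesulfonate of F1 (diastereomer mixture, configuration undefined) | CC(C)=CC(OS(C)(=O)=O)C1C(=O)c2ccc(OC(=O)C(C)(C)C)cc2Oc2cc(OC(=O)C(C)(C)C)c(CC=C(C)C)cc12
F0 | step 7 | none | none
F3 | step 6 | 2-allyl-10-oxo-10,11-dihydrodibenzo[b,f]oxepine-3,7-diyl bis(2,2-dimethylpropanoate) | C=CCc1cc2CC(=O)c3ccc(OC(=O)C(C)(C)C)cc3Oc2cc1OC(=O)C(C)(C)C
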